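**Retrosynthetic overview**
1. Siphulin is taken back to its tri-O-methyl ether tert-butyl ester (cleaved by BBr3). That compound is taken back to the same chromone with an extra carboxyl at C3, carried as a benzyl ester and removed by hydrogenolysis and loss of CO2.
2. Feature used: in ring B the ether bond O1–C8a stands ortho, through C4a, to the C4 carbonyl, so C8a can carry a fluoride that this carbonyl activates for SNAr. C3 lies between C2 and C4 as the central carbon of a 1,3-dicarbonyl unit.
3. Ring B is cut at C3–C4 and O1–C8a. Ring A arrives as 2-fluoro-6-heptyl-4-methoxybenzoyl chloride and ring C as a 4-aryl-3-oxobutanoate whose active CH2 becomes C3. Rings A and C are bought, and ring B is the only ring formed.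
4. Ring A piece: Kumada heptylation, bromination para to OMe, Br/Li exchange with CO2, then (COCl)2. Ring C piece: tert-butyl ester of 2,4-dimethoxy-6-methylbenzoic acid, lateral lithiation with CO2, then Masamune–Brooks extension.
5. The ring C carboxyl travels as a hindered tert-butyl ester rather than a methyl ester. This blocks Dieckmann and isocoumarin closure in the basic key step and removes a final saponification that neither the chromone nor the 2,4-dihydroxybenzoic acid would stand.

Key step: step 8

Remark: chromone numbering is used (O1, C2, C3, C4, C4a, C5 to C8, C8a), with ring A the benzo ring, ring B the pyranone and ring C the resorcylic acid ring; the target has no stereocentre; tricarbonyl 16 is drawn in its keto form although it should be largely enolised and configurationally labile.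

**Step 1**
Reactants: 1 1-bromo-3-fluoro-5-methoxybenzene; 2 heptylmagnesium bromide
Product: 3 1-fluoro-3-heptyl-5-methoxybenzene
Conditions: Pd(dppf)Cl2 (3 mol%), THF/Et2O, 0 °C to 50 °C
Reagents that add atoms: none
Why: Kumada–Corriu coupling, in which zerovalent palladium formed from Pd(dppf)Cl2 inserts only into the C–Br bond (C–F and C–OMe stay inert) and the wide bite angle of dppf favours reductive elimination over beta-hydride elimination of the primary alkyl group.

**Step 2**
Reactants: 3 1-fluoro-3-heptyl-5-methoxybenzene
Product: 4 2-bromo-1-fluoro-3-heptyl-5-methoxybenzene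
Conditions: NBS (1.05 equiv), MeCN, 0 °C to rt, dark
Reagents that add atoms: N-bromosuccinimide, O=C1CCC(=O)N1Br
Why: Electrophilic aromatic bromination with NBS in acetonitrile, a system known for para-selective bromination of anisoles including 3,5-disubstituted ones, should place bromine between the small fluorine and the heptyl group more reliably than a formylation would, and the polar, dark medium avoids benzylic radical bromination.

**Step 3**
Reactants: 4 2-bromo-1-fluoro-3-heptyl-5-methoxybenzene
Product: 6 2-fluoro-6-heptyl-4-methoxybenzoic acid, via aryllithium 5 (not isolated)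
Conditions: n-BuLi (1.05 equiv), THF, −78 °C; CO2 (dry gas), −78 °C to rt; 1 M HCl
Reagents that add atoms: carbon dioxide, O=C=O
Why: Bromine–lithium exchange followed by carboxylation, where exchange at −78 °C outruns deprotonation between F and OMe and the ortho-fluoroaryllithium is kept below the temperature at which it loses LiF to an aryne until CO2 traps it.

**Step 4**
Reactants: 6 2-fluoro-6-heptyl-4-methoxybenzoic acid
Product: 7 2-fluoro-6-heptyl-4-methoxybenzoyl chloride
Conditions: (COCl)2 (1.5 equiv), DMF (cat.), CH2Cl2, 0 °C to rt; evaporate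
Reagents that add atoms: oxalyl chloride, O=C(Cl)C(=O)Cl
Why: Acid chloride formation through the catalytic Vilsmeier-type chloroiminium salt, which works on hindered electron-rich benzoic acids, leaves only gaseous by-products and cannot form a ketene because there is no alpha hydrogen.

**Step 5**
Reactants: 8 2,4-dimethoxy-6-methylbenzoic acid
Product: 9 tert-butyl 2,4-dimethoxy-6-methylbenzoate
Conditions: Cl3CC(=NH)OtBu (2 equiv), BF3·OEt2 (cat.), CH2Cl2/cyclohexane, rt
Reagents that add atoms: tert-butyl 2,2,2-trichloroacetimidate, CC(C)(C)OC(=N)C(Cl)(Cl)Cl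
Why: Imidate esterification, in which the carboxyl oxygen is alkylated by a tert-butyl cation equivalent, so no attack is needed at the di-ortho-substituted acyl carbon that slows acyl-transfer esterifications.

**Step 6**
Reactants: 9 tert-butyl 2,4-dimethoxy-6-methylbenzoate
Product: 11 2-[2-(tert-butoxycarbonyl)-3,5-dimethoxyphenyl]acetic acid, via benzylic lithium species 10 (not isolated)
Conditions: LiN(iPr)2 (LDA, 1.2 equiv), THF, −78 °C; CO2 (dry gas), −78 °C to 0 °C; cold 0.5 M HCl to pH 3
Reagents that add atoms: carbon dioxide, O=C=O
Why: Lateral lithiation of an ortho-toluate and carboxylation, where the methyl group is deprotonated to an ester-conjugated benzylic anion, the bulky tert-butyl ester suppresses self-condensation, and CO2 gives the homophthalate half-acid with the two carboxyls already differentiated.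

**Step 7**
Reactants: 11 2-[2-(tert-butoxycarbonyl)-3,5-dimethoxyphenyl]acetic acid; 12 mono-benzyl malonate
Product: 14 benzyl 4-[2-(tert-butoxycarbonyl)-3,5-dimethoxyphenyl]-3-oxobutanoate, via acyl imidazolide 13 (not isolated)
Conditions: CDI (1.1 equiv), THF, rt; then 12 (1.5 equiv), MgCl2 (1.5 equiv), Et3N (3 equiv), premixed in MeCN, rt to 40 °C; cold 0.5 M HCl
Reagents that add atoms: none
Why: Masamune–Brooks chain extension, in which the magnesium chelate of the malonate half-ester is C-acylated by the imidazolide and loses CO2 to give the beta-ketoester under near-neutral conditions that leave the tert-butyl benzoate untouched.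

**Step 8**
Reactants: 7 2-fluoro-6-heptyl-4-methoxybenzoyl chloride; 14 benzyl 4-[2-(tert-butoxycarbonyl)-3,5-dimethoxyphenyl]-3-oxobutanoate
Product: 17 benzyl 2-{[2-(tert-butoxycarbonyl)-3,5-dimethoxyphenyl]methyl}-5-heptyl-7-methoxy-4-oxo-4H-chromene-3-carboxylate, via chloromagnesium enolate 15 (not isolated), via tricarbonyl 16 (not isolated)
Conditions: 14, MgCl2 (1.2 equiv), Et3N (2.5 equiv), MeCN, 0 °C; 7 (1.1 equiv), 0 °C to rt; then K2CO3 (3 equiv), DMF, 80 °C, argon, same flask
Reagents that add atoms: none
Why: Soft enolisation with MgCl2/Et3N gives the chelated Z-enolate 15, whose central carbon attacks acid chloride 7 (Rathke-type C-acylation, C3–C4 bond) to give tricarbonyl 16, which rests as its magnesium chelate until K2CO3 in DMF precipitates the magnesium and frees the potassium enolate. The oxygen of the former side-chain ketone then adds to C8a, the charge of the Meisenheimer adduct is taken up by C4a and the C4 carbonyl, and fluoride leaves (O1–C8a bond); this acylation/SNAr pair is the known route to chromone-3-carboxylates and, with enamines in place of enols, to quinolone antibacterials. Ring B closes as a six-membered ring by addition–elimination at an sp2 carbon: the breaking C–F bond is exocyclic, while the electron pair passes to C4a inside the new ring, so the addition is best counted as 6-endo-trig, and no stereocentre is formed. C- over O-acylation is secured by the magnesium chelate that ties up both enolate oxygens, and closure through the ketone oxygen rather than the ester oxygen follows from its higher charge density and from the stable vinylogous ester that results, while the aroyl oxygen cannot reach C8a. The 7-methoxy group is meta to C8a and therefore sits on no charge-bearing carbon of the adduct, so it does not cancel the activation by the ortho acyl group. The ring C tert-butyl ester, flanked by OMe and CH2, is too hindered to be attacked by C3, by the enolate oxygen or by the acidic C2–CH2 of the product, which shuts off the naphthol (Dieckmann) and isocoumarin closures open to a methyl ester.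

**Step 9**
Reactants: 17 benzyl 2-{[2-(tert-butoxycarbonyl)-3,5-dimethoxyphenyl]methyl}-5-heptyl-7-methoxy-4-oxo-4H-chromene-3-carboxylate
Product: 18 2-{[2-(tert-butoxycarbonyl)-3,5-dimethoxyphenyl]methyl}-5-heptyl-7-methoxy-4-oxo-4H-chromene-3-carboxylic acid
Conditions: H2 (1 atm), 10% Pd/C, EtOAc, rt
Reagents that add atoms: none
Why: Hydrogenolysis of the benzyl ester, orthogonal to the tert-butyl ester and the methyl ethers, with the tetrasubstituted push–pull C2=C3 bond of the chromone expected to resist reduction under these mild conditions.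

**Step 10**
Reactants: 18 2-{[2-(tert-butoxycarbonyl)-3,5-dimethoxyphenyl]methyl}-5-heptyl-7-methoxy-4-oxo-4H-chromene-3-carboxylic acid
Product: 19 tert-butyl 2-[(5-heptyl-7-methoxy-4-oxo-4H-chromen-2-yl)methyl]-4,6-dimethoxybenzoate
Conditions: pyridine, 115 °C, argon
Reagents that add atoms: none
Why: Thermal decarboxylation of a chromone-3-carboxylic acid (such acids are isolable and need heat), eased here because pyridine can shift a proton from the acidic C2–CH2 to C3 to give the 2-benzylidenechroman-4-one tautomer, a true beta-keto acid with sp3 C3 that loses CO2 through the usual cyclic transition state as in the Doebner decarboxylation of alkylidenemalonic acids, while the basic medium spares the tert-butyl ester.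

**Step 11**
Reactants: 19 tert-butyl 2-[(5-heptyl-7-methoxy-4-oxo-4H-chromen-2-yl)methyl]-4,6-dimethoxybenzoate
Product: 20 siphulin, 2-[(5-heptyl-7-hydroxy-4-oxo-4H-chromen-2-yl)methyl]-4,6-dihydroxybenzoic acid
Conditions: BBr3 (10 equiv), CH2Cl2, −78 °C to rt; ice-water, 0 °C
Reagents that add atoms: none
Why: Boron tribromide cleavage, in which each complexed methyl ether is demethylated by bromide in an SN2 step, the tert-butyl ester ionises at low temperature, and the ring C carboxyl stays bound as a boron salicylate chelate until the cold quench, so no base touches the chromone and no heat touches the decarboxylation-prone acid.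

**Compound list**
1 | 1-bromo-3-fluoro-5-methoxybenzene | COc1cc(F)cc(Br)c1 | starting material
2 | heptylmagnesium bromide | CCCCCCC[Mg]Br | starting material
3 | 1-fluoro-3-heptyl-5-methoxybenzene | CCCCCCCc1cc(F)cc(OC)c1 | intermediate
4 | 2-bromo-1-fluoro-3-heptyl-5-methoxybenzene | CCCCCCCc1cc(OC)cc(F)c1Br | intermediate
5 | (2-fluoro-6-heptyl-4-methoxyphenyl)lithium | [Li]c1c(F)cc(OC)cc1CCCCCCC | intermediate
6 | 2-fluoro-6-heptyl-4-methoxybenzoic acid | CCCCCCCc1cc(OC)cc(F)c1C(=O)O | intermediate
7 | 2-fluoro-6-heptyl-4-methoxybenzoyl chloride | CCCCCCCc1cc(OC)cc(F)c1C(=O)Cl | intermediate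
8 | 2,4-dimethoxy-6-methylbenzoic acid | Cc1cc(OC)cc(OC)c1C(=O)O | starting material
9 | tert-butyl 2,4-dimethoxy-6-methylbenzoate | Cc1cc(OC)cc(OC)c1C(=O)OC(C)(C)C | intermediate
10 | {[2-(tert-butoxycarbonyl)-3,5-dimethoxyphenyl]methyl}lithium | [Li]Cc1cc(OC)cc(OC)c1C(=O)OC(C)(C)C | intermediate
11 | 2-[2-(tert-butoxycarbonyl)-3,5-dimethoxyphenyl]acetic acid | COc1cc(OC)c(C(=O)OC(C)(C)C)c(CC(=O)O)c1 | intermediate
12 | mono-benzyl malonate (3-(benzyloxy)-3-oxopropanoic acid) | O=C(O)CC(=O)OCc1ccccc1 | starting material
13 | tert-butyl 2-[2-(1H-imidazol-1-yl)-2-oxoethyl]-4,6-dimethoxybenzoate | COc1cc(OC)c(C(=O)OC(C)(C)C)c(CC(=O)n2ccnc2)c1 | intermediate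
14 | benzyl 4-[2-(tert-butoxycarbonyl)-3,5-dimethoxyphenyl]-3-oxobutanoate | COc1cc(OC)c(C(=O)OC(C)(C)C)c(CC(=O)CC(=O)OCc2ccccc2)c1 | intermediate
15 | chloromagnesium (Z)-enolate of 14 | COc1cc(OC)c(C(=O)OC(C)(C)C)c(C/C(O[Mg]Cl)=C/C(=O)OCc2ccccc2)c1 | intermediate
16 | benzyl 4-[2-(tert-butoxycarbonyl)-3,5-dimethoxyphenyl]-2-(2-fluoro-6-heptyl-4-methoxybenzoyl)-3-oxobutanoate | CCCCCCCc1cc(OC)cc(F)c1C(=O)C(C(=O)OCc1ccccc1)C(=O)Cc1cc(OC)cc(OC)c1C(=O)OC(C)(C)C | intermediate
17 | benzyl 2-{[2-(tert-butoxycarbonyl)-3,5-dimethoxyphenyl]methyl}-5-heptyl-7-methoxy-4-oxo-4H-chromene-3-carboxylate | CCCCCCCc1cc(OC)cc2oc(Cc3cc(OC)cc(OC)c3C(=O)OC(C)(C)C)c(C(=O)OCc3ccccc3)c(=O)c12 | intermediate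
18 | 2-{[2-(tert-butoxycarbonyl)-3,5-dimethoxyphenyl]methyl}-5-heptyl-7-methoxy-4-oxo-4H-chromene-3-carboxylic acid | CCCCCCCc1cc(OC)cc2oc(Cc3cc(OC)cc(OC)c3C(=O)OC(C)(C)C)c(C(=O)O)c(=O)c12 | intermediate
19 | tert-butyl 2-[(5-heptyl-7-methoxy-4-oxo-4H-chromen-2-yl)methyl]-4,6-dimethoxybenzoate | CCCCCCCc1cc(OC)cc2oc(Cc3cc(OC)cc(OC)c3C(=O)OC(C)(C)C)cc(=O)c12 | intermediate
20 | siphulin | CCCCCCCc1cc(O)cc2oc(Cc3cc(O)cc(O)c3C(=O)O)cc(=O)c12 | target

**Total step count:** 11.
**Longest linear sequence:** 8 steps (steps 1 to 4, then 8 to 11). The ring C branch contributes steps 5 to 7.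

**Steps most likely to fail**

**Step 8.** The acid chloride is flanked by fluorine and heptyl, so C-acylation of the bulky enolate may be slow. O-acylation, hydrolysis or retro-Claisen loss of an acyl group could then overtake it.
- The fallback reverses the roles of acyl donor and acceptor. It sets out from 7 and 12.
- Compound 7 is added to the small magnesium chelate of 12 (MgCl2, Et3N, MeCN, 0 °C to rt). This decarboxylative acylation is the type used for hindered halobenzoylacetates, and it should give benzyl 3-(2-fluoro-6-heptyl-4-methoxyphenyl)-3-oxopropanoate F1.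
- F1 is then C-acylated under the same MgCl2/Et3N conditions by the unhindered acyl imidazolide 13, made from 11 with CDI. In this sequence the C2–C3 bond is formed last.
- The sequence comes back to the route at tricarbonyl 16, which is closed with K2CO3 in DMF to 17.

**Step 10.** Loss of CO2 may be too slow, because in the planar pyranone the C3–CO2H bond lies orthogonal to the pi system. The temperature needed may also start to cleave the tert-butyl ester.
- The fallback removes the carboxyl before ring B is closed. It sets out from 16, isolated by a cold acidic work-up after the acylation stage of step 8.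
- Hydrogenolysis (H2, Pd/C, EtOAc, rt) gives 4-[2-(tert-butoxycarbonyl)-3,5-dimethoxyphenyl]-2-(2-fluoro-6-heptyl-4-methoxybenzoyl)-3-oxobutanoic acid F2.
- F2 is an ordinary acyclic beta-keto acid and should lose CO2 at room temperature to give tert-butyl 2-[4-(2-fluoro-6-heptyl-4-methoxyphenyl)-2,4-dioxobutyl]-4,6-dimethoxybenzoate F3.
- K2CO3 in DMF at 80 to 100 °C then closes ring B by the same fluoride displacement and comes back to the route at 19.

**Step 11.** Three things may go wrong:
- cleavage of the non-chelated 7-methoxy group may stay incomplete;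
- the liberated tert-butyl cation may alkylate the electron-rich rings;
- the freed 2,4-dihydroxybenzoic acid may undergo protodecarboxylation in the HBr-rich medium.

The fallback separates the two tasks and changes the mechanism of ether cleavage. It sets out from 19.
- Nucleophilic SN2 demethylation with NaSEt (excess, DMF, 110 °C, argon) first deprotonates the C2–CH2 and so shields the chromone from thiolate addition. It leaves the hindered tert-butyl ester and should give tert-butyl 2-[(5-heptyl-7-hydroxy-4-oxo-4H-chromen-2-yl)methyl]-4,6-dihydroxybenzoate F4.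
- Brief acidolysis (TFA, Et3SiH as cation scavenger, CH2Cl2, 0 °C) then comes back to the route at 20.

**Further compounds**
F1 | step 8 | benzyl 3-(2-fluoro-6-heptyl-4-methoxyphenyl)-3-oxopropanoate | CCCCCCCc1cc(OC)cc(F)c1C(=O)CC(=O)OCc1ccccc1
F2 | step 10 | 4-[2-(tert-butoxycarbonyl)-3,5-dimethoxyphenyl]-2-(2-fluoro-6-heptyl-4-methoxybenzoyl)-3-oxobutanoic acid | CCCCCCCc1cc(OC)cc(F)c1C(=O)C(C(=O)O)C(=O)Cc1cc(OC)cc(OC)c1C(=O)OC(C)(C)C
F3 | step 10 | tert-butyl 2-[4-(2-fluoro-6-heptyl-4-methoxyphenyl)-2,4-dioxobutyl]-4,6-dimethoxybenzoate | CCCCCCCc1cc(OC)cc(F)c1C(=O)CC(=O)Cc1cc(OC)cc(OC)c1C(=O)OC(C)(C)C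
F4 | step 11 | tert-butyl 2-[(5-heptyl-7-hydroxy-4-oxo-4H-chromen-2-yl)methyl]-4,6-dihydroxybenzoate | CCCCCCCc1cc(O)cc2oc(Cc3cc(O)cc(O)c3C(=O)OC(C)(C)C)cc(=O)c12
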